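**Retrosynthetic overview**
1. The butenolide is closed last: target ⇐ (E)-γ-hydroxy enoic acid by photochemical E→Z isomerisation and lactonisation, after one global saponification.
2. C12–C13 is made by B-alkyl Suzuki coupling of a 9-vinyl decalin lactone with an (E)-vinyl iodide side chain; C16 comes from a chiral phosphoric acid-catalysed propargylation.
3. The 6α-oxygen is delivered from the C4 carboxylic acid by carboxylate-directed γ-C–H lactonisation; the acid itself is unmasked from a phenyl group with RuO4.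
4. Rings A then B form in one cascade: an IDPi Brønsted acid-catalysed enantioselective cyclisation of an achiral (E,E,E)-aryl triene acetate, terminated by the acetate (sets C4, C5, C10, C9, C8). The γ-lactone is the third ring, the butenolide the fourth.
5. The triene comes from geranyl acetate and phenylacetylene.

Assumption: decalin carbons carry labdane locants (C1–C10; C11, C12 on C9; side chain C13(Me)=C14–C15–C16, C16 = butenolide carbinol carbon); β is the face of the C10 methyl; on this numbering the target is 4R,5R,6S,8R,9R,10S,16R with a 13E alkene.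

**Step 1**
Reactants: 1 ethynylbenzene
Product: 3 (E)-(1-iodoprop-1-en-2-yl)benzene, via vinylalane 2 (not isolated)
Conditions: Me3Al (2 equiv), Cp2ZrCl2 (0.2 equiv), CH2Cl2, rt; then I2, THF, −30 → 0 °C
Reagents that add atoms: trimethylaluminium, C[Al](C)C; iodine, [I][I]
Why: Negishi zirconium-catalysed carboalumination adds Me and Al syn with Me on the internal carbon, and iodinolysis of the C–Al bond goes with retention, giving the E iodide.

**Step 2**
Reactants: 4 geranyl acetate
Product: 6 (2E,6E)-3,7-dimethyl-8-oxoocta-2,6-dien-1-yl acetate, via allylic alcohol 5 (not isolated)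
Conditions: SeO2 (0.1 equiv), t-BuOOH (3 equiv), salicylic acid (0.1 equiv), CH2Cl2, rt; filter, then MnO2 (10 equiv), CH2Cl2, rt
Reagents that add atoms: tert-butyl hydroperoxide, CC(C)(C)OO
Why: SeO2 allylic oxidation (ene reaction then 2,3-sigmatropic shift) selects the E-methyl of the terminal alkene because the 2,3-alkene is deactivated by the allylic acetate, and MnO2 takes the allylic alcohol to the enal.

**Step 3**
Reactants: 6 (2E,6E)-3,7-dimethyl-8-oxoocta-2,6-dien-1-yl acetate
Product: 7 (2E,6E)-3,7-dimethylnona-2,6,8-trien-1-yl acetate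
Conditions: Ph3PCH3Br (1.1 equiv), KN(SiMe3)2 (1.05 equiv), THF, −78 → 0 °C
Reagents that add atoms: methyltriphenylphosphonium bromide, [Br-].C[P+](c1ccccc1)(c1ccccc1)c1ccccc1
Why: Wittig methylenation of the enal is much faster than attack of the ylide on the acetate at low temperature and leaves both trisubstituted alkenes untouched.

**Step 4**
Reactants: 7 (2E,6E)-3,7-dimethylnona-2,6,8-trien-1-yl acetate; 3 (E)-(1-iodoprop-1-en-2-yl)benzene
Product: 9 (2E,6E,10E)-3,7-dimethyl-11-phenyldodeca-2,6,10-trien-1-yl acetate, via alkylborane 8 (not isolated)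
Conditions: 9-BBN (1.1 equiv), THF, 0 °C → rt; then 3 (1.05 equiv), Pd(dppf)Cl2 (5 mol%), AsPh3 (10 mol%), Cs2CO3 (2 equiv), DMF/H2O, rt
Reagents that add atoms: none
Why: 9-BBN hydroborates only the monosubstituted terminal alkene of the diene (anti-Markovnikov), and the B-alkyl Suzuki–Miyaura coupling keeps the E geometry of the vinyl iodide; at room temperature the allylic acetate is not ionised by zerovalent palladium.

**Step 5**
Reactants: 9 (2E,6E,10E)-3,7-dimethyl-11-phenyldodeca-2,6,10-trien-1-yl acetate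
Product: 11 9β-(acetoxymethyl)-4β,8β,10β-trimethyl-4α-phenyl-trans-decalin-8α-ol, via dioxanylium ion 10 (not isolated)
Conditions: confined chiral imidodiphosphorimidate (IDPi) Brønsted acid (5 mol%; the enantiomer that gives the drawn configuration of 11), H2O (1.5 equiv), (CF3)2CHOH/CH2Cl2, −30 °C, 48 h; aq. NaHCO3
Reagents that add atoms: water, O
Why: Proposed new method: the confined strong acid protonates the most basic alkene (the 2-aryl alkene) to a tertiary benzylic cation held as a contact ion pair in the chiral cavity. The E,E,E-triene folds chair–chair, so C4–C5 and C10–C9 form by anti additions (trans-decalin, E-aryl group equatorial = 4α). The C8 cation is trapped on its α face by the acetate carbonyl oxygen as the six-membered acetoxonium ion 10. Water opens 10 to the tertiary alcohol and primary acetate and returns the proton for turnover, so C4, C5, C10, C9 and C8 are set in one step from an achiral substrate. The closest known reactions are the IDPi-catalysed cyclisation of homofarnesol to ambrox and the superacid cyclisation of farnesyl acetate with acetate participation; an aryl-stabilised initiating cation combined with ester-carbonyl termination under chiral Brønsted acid control has not been shown.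

**Step 6**
Reactants: 11 9β-(acetoxymethyl)-4β,8β,10β-trimethyl-4α-phenyl-trans-decalin-8α-ol
Product: 12 9β-(acetoxymethyl)-8α-hydroxy-4β,8β,10β-trimethyl-trans-decalin-4α-carboxylic acid
Conditions: RuCl3·xH2O (5 mol%), NaIO4 (15 equiv), CCl4/MeCN/H2O (2:2:3), rt
Reagents that add atoms: sodium periodate, [Na+].[O-]I(=O)(=O)=O; water, O
Why: RuO4 generated in situ degrades the phenyl ring to a carboxylic acid (Sharpless arene oxidation) without touching the quaternary C4, the acetate or the tertiary alcohol, and there is no alkene left in the molecule.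

**Step 7**
Reactants: 12 9β-(acetoxymethyl)-8α-hydroxy-4β,8β,10β-trimethyl-trans-decalin-4α-carboxylic acid
Product: 13 9β-(acetoxymethyl)-8α-hydroxy-4β,8β,10β-trimethyl-trans-decalin-4α-carboxylic acid 6α-lactone
Conditions: [Mn(OTf)2(TIPS-pdp)] (2 mol%; matched enantiomer), H2O2 (50% aq., 2.5 equiv, syringe pump), (CF3)2CHOH, 0 °C
Reagents that add atoms: none
Why: Carboxylate-directed manganese-catalysed γ-C(sp3)–H lactonisation (hydrogen abstraction by the carboxylate-bound manganese-oxo, then carboxylate rebound): only the equatorial 6α-H lies peri to the equatorial 4α-carboxylate (the other γ-position, C2, is out of reach on the locked ring), and rebound on the same face gives the 6α-oxygen.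

**Step 8**
Reactants: 13 9β-(acetoxymethyl)-8α-hydroxy-4β,8β,10β-trimethyl-trans-decalin-4α-carboxylic acid 6α-lactone
Product: 14 8α-hydroxy-9β-(hydroxymethyl)-4β,8β,10β-trimethyl-trans-decalin-4α-carboxylic acid 6α-lactone
Conditions: K2CO3 (0.5 equiv), MeOH, 0 °C → rt
Reagents that add atoms: none
Why: Base-catalysed transesterification removes the unhindered primary acetate, while the neopentyl γ-lactone either survives or recloses.

**Step 9**
Reactants: 14 8α-hydroxy-9β-(hydroxymethyl)-4β,8β,10β-trimethyl-trans-decalin-4α-carboxylic acid 6α-lactone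
Product: 15 9β-formyl-8α-hydroxy-4β,8β,10β-trimethyl-trans-decalin-4α-carboxylic acid 6α-lactone
Conditions: TEMPO (0.1 equiv), PhI(OAc)2 (1.2 equiv), CH2Cl2, rt
Reagents that add atoms: none
Why: Oxoammonium (TEMPO) oxidation stops at the aldehyde and leaves the tertiary alcohol alone; the equatorial formyl group at C9 is the stable epimer.

**Step 10**
Reactants: 15 9β-formyl-8α-hydroxy-4β,8β,10β-trimethyl-trans-decalin-4α-carboxylic acid 6α-lactone
Product: 16 8α-hydroxy-4β,8β,10β-trimethyl-9β-vinyl-trans-decalin-4α-carboxylic acid 6α-lactone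
Conditions: Ph3PCH3Br (3 equiv), KN(SiMe3)2 (2.8 equiv), THF, −78 → 0 °C
Reagents that add atoms: methyltriphenylphosphonium bromide, [Br-].C[P+](c1ccccc1)(c1ccccc1)c1ccccc1
Why: Wittig methylenation of the β-hydroxy aldehyde with excess ylide at low temperature outruns retro-aldol cleavage and does not attack the hindered lactone.

**Step 11**
Reactants: 17 but-2-yn-1-ol
Product: 18 but-2-yn-1-yl methyl carbonate
Conditions: ClCO2Me (1.2 equiv), pyridine, CH2Cl2, 0 °C
Reagents that add atoms: methyl chloroformate, COC(=O)Cl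
Why: Simple O-acylation of a primary alcohol gives the propargylic carbonate needed as leaving group.

**Step 12**
Reactants: 18 but-2-yn-1-yl methyl carbonate
Product: 19 2-(buta-2,3-dien-2-yl)-4,4,5,5-tetramethyl-1,3,2-dioxaborolane
Conditions: B2pin2 (1.1 equiv), CuCl (5 mol%), KOtBu (5 mol%), Xantphos (5 mol%), THF, rt
Reagents that add atoms: bis(pinacolato)diboron, CC1(C)OB(OC1(C)C)B1OC(C)(C)C(C)(C)O1
Why: Copper-catalysed γ-selective (SN2′) borylation of propargylic carbonates puts boron on the methyl-bearing alkyne carbon and gives the allenylboronate.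

**Step 13**
Reactants: 20 ethyl (E)-3-methyl-4-oxobut-2-enoate; 19 2-(buta-2,3-dien-2-yl)-4,4,5,5-tetramethyl-1,3,2-dioxaborolane
Product: 22 ethyl (R,E)-3-methyl-4-[(triethylsilyl)oxy]oct-2-en-6-ynoate, via homopropargylic alcohol 21 (not isolated)
Conditions: (R)-TRIP phosphoric acid (5 mol%), 4 Å MS, toluene, −20 °C; aq. NaHCO3 work-up; crude 21, Et3SiCl, imidazole, CH2Cl2, 0 °C
Reagents that add atoms: chlorotriethylsilane, CC[Si](Cl)(CC)CC
Why: Chiral phosphoric acid-catalysed allenylboration (propargylation) goes through a closed six-membered transition state with the acid hydrogen-bonded to the boronate oxygen. Re-face attack on the enal (the sense seen with aromatic aldehydes) gives the 4R carbinol (future C16), and the E-enoate cannot lactonise, so the alcohol is simply silylated.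

**Step 14**
Reactants: 22 ethyl (R,E)-3-methyl-4-[(triethylsilyl)oxy]oct-2-en-6-ynoate
Product: 24 ethyl (R,2E,6E)-7-iodo-3-methyl-4-[(triethylsilyl)oxy]octa-2,6-dienoate, via alkenylzirconocene 23 (not isolated)
Conditions: Cp2Zr(H)Cl (2 equiv), THF, rt → 40 °C; then I2, THF, 0 °C
Reagents that add atoms: iodine, [I][I]
Why: Hydrozirconation is syn and, after equilibration with excess hydride, places zirconium on the less hindered methyl-bearing alkyne carbon; iodinolysis with retention gives the (E)-2-iodo-2-alkene, and the alkyne reacts faster than the hindered enoate.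

**Step 15**
Reactants: 16 8α-hydroxy-4β,8β,10β-trimethyl-9β-vinyl-trans-decalin-4α-carboxylic acid 6α-lactone; 24 ethyl (R,2E,6E)-7-iodo-3-methyl-4-[(triethylsilyl)oxy]octa-2,6-dienoate
Product: 26 9β-[(3E,6R,7E)-8-(ethoxycarbonyl)-3,7-dimethyl-6-(triethylsilyloxy)octa-3,7-dien-1-yl]-8α-hydroxy-4β,8β,10β-trimethyl-trans-decalin-4α-carboxylic acid 6α-lactone, via alkylborane 25 (not isolated)
Conditions: 9-BBN (1.5 equiv), THF, rt → 40 °C; then 24 (1.1 equiv), Pd(dppf)Cl2 (5 mol%), AsPh3 (10 mol%), Cs2CO3 (3 equiv), DMF/THF/H2O, rt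
Reagents that add atoms: none
Why: Anti-Markovnikov hydroboration of the only alkene followed by B-alkyl Suzuki–Miyaura coupling forms C12–C13 with retention, fixing the 13E alkene; no base-sensitive butenolide is present yet.

**Step 16**
Reactants: 26 the Suzuki product of step 15
Product: 27 9β-[(3E,6R,7E)-8-carboxy-6-hydroxy-3,7-dimethylocta-3,7-dien-1-yl]-6α,8α-dihydroxy-4β,8β,10β-trimethyl-trans-decalin-4α-carboxylic acid
Conditions: KOH (8 equiv), MeOH/H2O (4:1), 60 °C; then 1 M HCl to pH 3, THF/H2O, 0 °C, 1 h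
Reagents that add atoms: potassium hydroxide, [K+].[OH-]
Why: Saponification opens the γ-lactone and the ethyl ester, and the brief acidic work-up removes the triethylsilyl ether. The E geometry prevents ring closure, so C16 is never exposed to base as an acidic butenolide γ-CH.

**Step 17**
Reactants: 27 the (7E)-trihydroxy diacid of step 16
Product: 29 (4R,5R,6S,8R,9R,10S)-6α,8α-dihydroxy-4β,8β,10β-trimethyl-9β-{(3E)-3-methyl-5-[(2R)-3-methyl-5-oxo-2,5-dihydrofuran-2-yl]pent-3-en-1-yl}-trans-decalin-4α-carboxylic acid, via Z-hydroxy acid 28 (not isolated)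
Conditions: hν (254 nm, quartz), degassed MeCN, rt; then stand at rt
Reagents that add atoms: none
Why: Direct excitation of the α,β-unsaturated acid (the only chromophore at this wavelength) equilibrates E and Z isomers, and the Z acid is drained irreversibly by spontaneous lactonisation onto the C16 hydroxyl (photochemical E→Z isomerisation–lactonisation); the C16–O bond is not broken and the isolated 13E alkene is not excited.

**Compound list**
1 | ethynylbenzene | C#Cc1ccccc1 | starting material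
2 | (E)-dimethyl(2-phenylprop-1-en-1-yl)alumane | C/C(=C\[Al](C)C)c1ccccc1 | intermediate (not isolated)
3 | (E)-(1-iodoprop-1-en-2-yl)benzene | C/C(=C\I)c1ccccc1 | intermediate
4 | geranyl acetate, (2E)-3,7-dimethylocta-2,6-dien-1-yl acetate | CC(C)=CCC/C(C)=C/COC(C)=O | starting material
5 | (2E,6E)-8-hydroxy-3,7-dimethylocta-2,6-dien-1-yl acetate | OC/C(C)=C/CC/C(C)=C/COC(C)=O | intermediate (not isolated)
6 | (2E,6E)-3,7-dimethyl-8-oxoocta-2,6-dien-1-yl acetate | O=C/C(C)=C/CC/C(C)=C/COC(C)=O | intermediate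
7 | (2E,6E)-3,7-dimethylnona-2,6,8-trien-1-yl acetate | C=C/C(C)=C/CC/C(C)=C/COC(C)=O | intermediate
8 | (2E,6E)-9-(9-borabicyclo[3.3.1]nonan-9-yl)-3,7-dimethylnona-2,6-dien-1-yl acetate | CC(=O)OC/C=C(\C)CC/C=C(\C)CCB1C2CCCC1CCC2 | intermediate (not isolated)
9 | (2E,6E,10E)-3,7-dimethyl-11-phenyldodeca-2,6,10-trien-1-yl acetate | CC(=O)OC/C=C(\C)CC/C=C(\C)CC/C=C(\C)c1ccccc1 | intermediate
10 | trans-fused 2-methyl-1,3-dioxan-2-ylium ion bridging O–C8(α) and O–C11 of the 4α-phenyl decalin (IDPi counter-anion) | CC1=[O+]C[C@@H]2[C@@]3(C)CCC[C@@](C)(c4ccccc4)[C@@H]3CC[C@@]2(C)O1 | intermediate (not isolated)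
11 | 9β-(acetoxymethyl)-4β,8β,10β-trimethyl-4α-phenyl-trans-decalin-8α-ol (5α-H, 9α-H) | CC(=O)OC[C@@H]1[C@@]2(C)CCC[C@@](C)(c3ccccc3)[C@@H]2CC[C@@]1(C)O | intermediate
12 | 9β-(acetoxymethyl)-8α-hydroxy-4β,8β,10β-trimethyl-trans-decalin-4α-carboxylic acid | CC(=O)OC[C@@H]1[C@@]2(C)CCC[C@@](C)(C(=O)O)[C@@H]2CC[C@@]1(C)O | intermediate
13 | 6α-lactone of 12 (γ-lactone from the C4α carboxyl to O–C6α) | CC(=O)OC[C@@H]1[C@@]2(C)CCC[C@@](C)(C(=O)O3)[C@@H]2[C@@H]3C[C@@]1(C)O | intermediate
14 | 8α-hydroxy-9β-(hydroxymethyl)-4β,8β,10β-trimethyl-trans-decalin-4α-carboxylic acid 6α-lactone | OC[C@@H]1[C@@]2(C)CCC[C@@](C)(C(=O)O3)[C@@H]2[C@@H]3C[C@@]1(C)O | intermediate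
15 | 9β-formyl-8α-hydroxy-4β,8β,10β-trimethyl-trans-decalin-4α-carboxylic acid 6α-lactone | O=C[C@@H]1[C@@]2(C)CCC[C@@](C)(C(=O)O3)[C@@H]2[C@@H]3C[C@@]1(C)O | intermediate
16 | 8α-hydroxy-4β,8β,10β-trimethyl-9β-vinyl-trans-decalin-4α-carboxylic acid 6α-lactone | C=C[C@@H]1[C@@]2(C)CCC[C@@](C)(C(=O)O3)[C@@H]2[C@@H]3C[C@@]1(C)O | intermediate
17 | but-2-yn-1-ol | CC#CCO | starting material
18 | but-2-yn-1-yl methyl carbonate | CC#CCOC(=O)OC | intermediate
19 | 2-(buta-2,3-dien-2-yl)-4,4,5,5-tetramethyl-1,3,2-dioxaborolane | C=C=C(C)B1OC(C)(C)C(C)(C)O1 | intermediate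
20 | ethyl (E)-3-methyl-4-oxobut-2-enoate | CCOC(=O)/C=C(\C)C=O | starting material
21 | ethyl (R,E)-4-hydroxy-3-methyloct-2-en-6-ynoate | CCOC(=O)/C=C(\C)[C@H](O)CC#CC | intermediate (not isolated)
22 | ethyl (R,E)-3-methyl-4-[(triethylsilyl)oxy]oct-2-en-6-ynoate | CCOC(=O)/C=C(\C)[C@H](O[Si](CC)(CC)CC)CC#CC | intermediate
23 | ethyl (R,2E,6E)-7-[chlorobis(cyclopentadienyl)zirconio]-3-methyl-4-[(triethylsilyl)oxy]octa-2,6-dienoate | CCOC(=O)/C=C(\C)[C@H](O[Si](CC)(CC)CC)C/C=C(\C)[Zr](Cl)(C1C=CC=C1)C1C=CC=C1 | intermediate (not isolated)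
24 | ethyl (R,2E,6E)-7-iodo-3-methyl-4-[(triethylsilyl)oxy]octa-2,6-dienoate | CCOC(=O)/C=C(\C)[C@H](O[Si](CC)(CC)CC)C/C=C(\C)I | intermediate
25 | 9-BBN adduct of 16: 9β-[2-(9-borabicyclo[3.3.1]nonan-9-yl)ethyl]-8α-hydroxy-4β,8β,10β-trimethyl-trans-decalin-4α-carboxylic acid 6α-lactone | C(B4C5CCCC4CCC5)C[C@@H]1[C@@]2(C)CCC[C@@](C)(C(=O)O3)[C@@H]2[C@@H]3C[C@@]1(C)O | intermediate (not isolated)
26 | 9β-[(3E,6R,7E)-8-(ethoxycarbonyl)-3,7-dimethyl-6-(triethylsilyloxy)octa-3,7-dien-1-yl]-8α-hydroxy-4β,8β,10β-trimethyl-trans-decalin-4α-carboxylic acid 6α-lactone | CCOC(=O)/C=C(\C)[C@H](O[Si](CC)(CC)CC)C/C=C(\C)CC[C@@H]1[C@@]2(C)CCC[C@@](C)(C(=O)O3)[C@@H]2[C@@H]3C[C@@]1(C)O | intermediate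
27 | 9β-[(3E,6R,7E)-8-carboxy-6-hydroxy-3,7-dimethylocta-3,7-dien-1-yl]-6α,8α-dihydroxy-4β,8β,10β-trimethyl-trans-decalin-4α-carboxylic acid | OC(=O)/C=C(\C)[C@H](O)C/C=C(\C)CC[C@@H]1[C@@]2(C)CCC[C@@](C)(C(=O)O)[C@@H]2[C@@H](O)C[C@@]1(C)O | intermediate
28 | the (7Z) isomer of 27 | OC(=O)/C=C(/C)[C@H](O)C/C=C(\C)CC[C@@H]1[C@@]2(C)CCC[C@@](C)(C(=O)O)[C@@H]2[C@@H](O)C[C@@]1(C)O | intermediate (not isolated)
29 | (4R,5R,6S,8R,9R,10S)-6α,8α-dihydroxy-4β,8β,10β-trimethyl-9β-{(3E)-3-methyl-5-[(2R)-3-methyl-5-oxo-2,5-dihydrofuran-2-yl]pent-3-en-1-yl}-trans-decalin-4α-carboxylic acid (CNP0387770.1) | CC1=CC(=O)O[C@@H]1C/C=C(\C)CC[C@@H]1[C@@]2(C)CCC[C@@](C)(C(=O)O)[C@@H]2[C@@H](O)C[C@@]1(C)O | target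

**Step count**
Total: 17 steps. Longest linear sequence: 12 steps (geranyl acetate 4 → steps 2–10, then 15–17).

**Three steps most likely to fail, with fallbacks**

Step 5 (the proposed new cyclisation). The aryl-stabilised cation may be too long-lived for good enantiocontrol, or water may lower the acidity too far. Fallback, from 9, back at 12: cyclise 9 with ClSO3H in 2-nitropropane at −78 °C, the established superacid cyclisation of farnesyl-type acetates with acetate participation, to the racemic hydroxy acetate F1. Oxidise its phenyl ring exactly as in step 6 to the racemic acid F2. Resolve F2 by fractional crystallisation with 1-phenylethylamine (whichever enantiomer gives the less soluble salt with 12) to the 1-phenylethylammonium salt of 12 F3, and release enantiopure 12 with dilute HCl.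

Step 7 (γ-C–H lactonisation). The peri hydrogen may be abstracted too slowly, or other C–H bonds may be oxidised. Fallback, from 12, back at 13: switch to amidyl-radical hydrogen transfer. Carbonyldiimidazole then NH3 gives the primary carboxamide F4. N-(trimethylsilyl)imidazole gives its 8-O-trimethylsilyl ether F5, which masks the tertiary alcohol against hypoiodite formation. PhI(OAc)2/I2 under visible light in CH2Cl2 generates the N-iodoamide; 1,5-hydrogen transfer from C6 and ring closure give the iminolactone F6 (Hofmann–Löffler–Freytag-type lactonisation of a primary amide). Aqueous HCl/THF hydrolyses the imine and the silyl ether to 13.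

Step 17 (photochemical isomerisation–lactonisation). Photodeconjugation or secondary photochemistry of the product may compete. Fallback, from 16 and 19, back at 29: carry a pre-formed Z butenolide instead. Commercial 5-hydroxy-4-methylfuran-2(5H)-one F7 is alkylated on its ring-opened carboxylate (MeI, KHCO3, DMF) to methyl (Z)-3-methyl-4-oxobut-2-enoate F8. Propargylation with 19 under the step 13 catalyst, then acid-catalysed lactonisation of the Z hydroxy ester, gives (R)-5-(but-2-yn-1-yl)-4-methylfuran-2(5H)-one F9. Hydrozirconation–iodination as in step 14 gives (R)-5-[(E)-3-iodobut-2-en-1-yl]-4-methylfuran-2(5H)-one F10. Separately, 16 is saponified (KOH, MeOH/H2O; then pH 4) to the 9β-vinyl dihydroxy acid F11 and hydroborated with excess 9-BBN to the alkylborane F12. F12 is coupled with F10 through its pre-formed hydroxyborate (1 equiv KOH per boron, Pd(dppf)Cl2, AsPh3, THF/DMF, rt), so that the epimerisable butenolide never meets free base, giving 29.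

**Further compounds**
F1 | step 5 | racemic 9β-(acetoxymethyl)-4β,8β,10β-trimethyl-4α-phenyl-trans-decalin-8α-ol | CC(=O)OC[C@@H]1[C@@]2(C)CCC[C@@](C)(c3ccccc3)[C@@H]2CC[C@@]1(C)O.CC(=O)OC[C@H]1[C@]2(C)CCC[C@](C)(c3ccccc3)[C@H]2CC[C@]1(C)O
F2 | step 5 | racemic 9β-(acetoxymethyl)-8α-hydroxy-4β,8β,10β-trimethyl-trans-decalin-4α-carboxylic acid | CC(=O)OC[C@@H]1[C@@]2(C)CCC[C@@](C)(C(=O)O)[C@@H]2CC[C@@]1(C)O.CC(=O)OC[C@H]1[C@]2(C)CCC[C@](C)(C(=O)O)[C@H]2CC[C@]1(C)O
F3 | step 5 | 1-phenylethylammonium salt of 12 (the SMILES omits the configuration of the enantiopure amine) | CC([NH3+])c1ccccc1.CC(=O)OC[C@@H]1[C@@]2(C)CCC[C@@](C)(C([O-])=O)[C@@H]2CC[C@@]1(C)O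
F4 | step 7 | 9β-(acetoxymethyl)-8α-hydroxy-4β,8β,10β-trimethyl-trans-decalin-4α-carboxamide | CC(=O)OC[C@@H]1[C@@]2(C)CCC[C@@](C)(C(N)=O)[C@@H]2CC[C@@]1(C)O
F5 | step 7 | 8-O-trimethylsilyl ether of F4 | CC(=O)OC[C@@H]1[C@@]2(C)CCC[C@@](C)(C(N)=O)[C@@H]2CC[C@@]1(C)O[Si](C)(C)C
F6 | step 7 | 6α-iminolactone of F5 | CC(=O)OC[C@@H]1[C@@]2(C)CCC[C@@](C)(C(=N)O3)[C@@H]2[C@@H]3C[C@@]1(C)O[Si](C)(C)C
F7 | step 17 | 5-hydroxy-4-methylfuran-2(5H)-one (racemic, configurationally labile lactol) | CC1=CC(=O)OC1O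
F8 | step 17 | methyl (Z)-3-methyl-4-oxobut-2-enoate | COC(=O)/C=C(/C)C=O
F9 | step 17 | (R)-5-(but-2-yn-1-yl)-4-methylfuran-2(5H)-one | CC1=CC(=O)O[C@@H]1CC#CC
F10 | step 17 | (R)-5-[(E)-3-iodobut-2-en-1-yl]-4-methylfuran-2(5H)-one | CC1=CC(=O)O[C@@H]1C/C=C(\C)I
F11 | step 17 | 6α,8α-dihydroxy-4β,8β,10β-trimethyl-9β-vinyl-trans-decalin-4α-carboxylic acid | C=C[C@@H]1[C@@]2(C)CCC[C@@](C)(C(=O)O)[C@@H]2[C@@H](O)C[C@@]1(C)O
F12 | step 17 | 9-BBN adduct of F11 (acid and hydroxyls transiently O-borylated) | C(B4C5CCCC4CCC5)C[C@@H]1[C@@]2(C)CCC[C@@](C)(C(=O)O)[C@@H]2[C@@H](O)C[C@@]1(C)O
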